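The data stem from a simulated flask from invented constants.

80.0 % is the number I began with for this flask: it is the trap ceiling θ, the capture agent charged, 10.0 mM, over the free catalyst charged, 12.5 mM. In the proposed scheme, catalyst intermediate B meets capture agent and gives the trapped intermediate, an off-cycle species, so one capture agent locks away one catalyst.

all flasks: free catalyst 2.5 mol%

| flask | starting material | second substrate | coupling partner | capture agent | remark |
|---|---|---|---|---|---|
| Saturday's | 0.70 M | 1 equiv | 3 equiv | 10 mM | run made earlier |
| flask | 0.50 M | 1.00 equiv | 3.00 equiv | 10.0 mM |  |

Saturday's run (percent of the starting material charged)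

| time / h | target / % | starting material / % |
|---|---|---|
| 0.667 | 60.2 | 39.0 |
| 1.33 | 88.3 | 11.4 |
| 2.50 | 99.7 | 1.4 |
| 4.00 | 100.7 | 0 |
| 8.00 | 100.1 | 0.2 |

(scatter of a reading: 1 percentage point)

- apparent order in coupling partner when 50 % of the starting material are converted (percent change of the rate of making target for one percent more coupling partner charged)
- apparent order in free catalyst when 50 % of the starting material are converted (percent change of the rate of making target for one percent more free catalyst charged)

I kept the books on the starting material first. In Saturday's run, target plus starting material came to 99.2 % at 0.667 h and 100 % at 8.00 h, within the scatter of 1 percentage point per reading. So I booked the starting material of this flask to target, apart from what catalyst intermediate A holds, which cannot exceed 2.5 mol%.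

The catalyst has a second ledger, whose entries are free catalyst, the two intermediates and the trapped share s. I froze the trapped amount against a change in the catalyst charged. The working catalyst is then the charge minus that amount, and the apparent order in free catalyst is n = 1/(1 − s), which runs from 1 up to 5.00 at s = θ.

Saturday's run had θ = 57.1 %, yet the first-order constant I read off its scattered starting material readings was higher in the second interval, 1.86 h⁻¹, than in the first, 1.41 h⁻¹. I took that as a sign that trapping in Saturday's run had not reached its ceiling near half conversion. For this flask I guessed s = 20.0 %, a quarter of θ, and so n = 1.25. For coupling partner, which no run varied, I guessed order 1.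

The forecast differed from me, with 0.5 and 3, saying “Catalyst is the catch”.

This flask gave 1.1 in coupling partner and 1.2 in free catalyst at 0.714 h, against my 1 and 1.25.

    starting material + free catalyst ⇌ catalyst intermediate A (K = 32.1 M⁻¹, k = 8.39 M⁻¹ min⁻¹)
    coupling partner + catalyst intermediate A → free catalyst + target (k = 0.542 M⁻¹ min⁻¹)
    second substrate + free catalyst ⇌ catalyst intermediate B (K = 1.37 M⁻¹, k = 2.98 M⁻¹ min⁻¹)
    coupling partner + catalyst intermediate B → free catalyst + second product (k = 0.935 M⁻¹ min⁻¹)
    catalyst intermediate B + capture agent → trapped intermediate (k = 5.11 M⁻¹ min⁻¹)

The coupling of catalyst intermediate A ran while starting material was there: it reached half of its turnover up to 10.0 h by 0.741 h and 88 % by 2.00 h, with starting material at 37.2 % after 1.00 h and 0.359 % after 5.00 h. Trapping ran on beyond that, taking the trapped intermediate from 22.4 % of the catalyst at 1.00 h to 77.6 % at 100 h, when capture agent stood at 3.01 % of its charge and θ times the capture agent used gives 77.6 %.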